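## Analysis of the target

1. Rhoiptelol B (16) is a 1,7-diarylheptanoid with chain C1–C7. C1 carries a 4-hydroxy-3-methoxyphenyl (guaiacyl) ring, C7 a 4-hydroxyphenyl ring, and C3 and C6 carry hydroxyls. One oxygen (called O5 here) bridges C5 and C1, so O5–C1–C2–C3–C4–C5 is an oxane ring.
2. The stereocentres are C1 (R), C3 (S), C5 (S) and C6 (S). On the chair, the aryl group at C1 and the side chain at C5 are cis and equatorial, and the C3 hydroxyl is trans to both and axial. The exocyclic C6 carbinol is threo (1,2-syn) to C5–O5, and along the open chain C3–O and C5–O are 1,3-syn.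
3. The route is built on one feature: O5 with C1–C6 is a 2,4-dideoxyhexopyranose whose anomeric carbon C1 bears an aryl group instead of OH, that is, a C-aryl glycoside.
4. In this unit C2 and C4 are bare CH2 groups and oxygen sits on C1, C3 and C5. C1–C2, C3–C4 and C5–C6 are therefore three head-to-tail two-carbon aldehyde units, and the trans C3-OH/C5-substituent pattern belongs to the D-erythro series.
5. A second feature is that C1–O5 is a p-hydroxybenzyl (protected: p-alkoxybenzyl) ether that ionises reversibly. C1 can thus be left to thermodynamic control, but the same bond is the weak point towards acid, hydrogenolysis and, through a p-quinone methide, base.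
6. The two free phenols are sensitive to oxidation. C3–OH is β to C1, so loss of a proton from a C1 cation would give a styrene whose allylic C3–OH could ionise in turn.
7. The synthesis is hard for three reasons: chair-type cationic ring closures do not deliver the axial C3 hydroxyl, C6 lies outside the control of the ring, and four stereocentres sit on seven unbranched carbons, which invites a costly centre-by-centre build-up.

## Retrosynthetic reasoning

**Phenol O–H (16 ⇒ 15).** Only the two phenols are masked, as benzyl ethers, because both aryl groups enter as organomagnesium reagents. The ethers come with the purchased building blocks, so no protection step is spent. The forward reaction must cleave two aryl benzyl ethers and spare the benzylic C1–O5 bond.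

**C6–C7 (15 ⇒ 12 + 14).**
- The cut is made at the C6 carbinol, on the side away from the ring.
- The whole right-hand part becomes the benzylic Grignard reagent 14, made from the commercial chloride 13.
- C6 becomes an aldehyde directly on C5, where O5 acts as an α-alkoxy group. A five-membered magnesium chelate between O5 and the aldehyde oxygen exposes the face that leads to the threo (6S) carbinol.
- A cut at C5–C6 would need a three-carbon α-oxygenated aldehyde with its own labile stereocentre, and it would destroy the six-carbon sugar pattern.
- What is left, 12, is a six-carbon C-aryl glycoside.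

**Oxidation level at C6 (12 ⇒ 11).** The aldehyde is traced back to a primary alcohol. The forward step must oxidise a primary alcohol next to a free axial secondary one. This is an ordinary selectivity, and it is helped because C3–OH and C6 are trans on the ring and cannot form a lactol.

**C1–O5 (11 ⇒ 10).**
- The ring is opened at the p-alkoxybenzyl ether bond, not at C5–O5, because only C1 can ionise.
- C1 then needs no stereocontrol at all. Both epimers of the benzylic alcohol 10 pass through the same cation, and the closure is reversible, so the diequatorial 2,6-cis oxane is the resting state.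
- The forward step must ionise C1 alone and close on O5 (six-membered), not on O6 (seven) or O3 (four).

**C1–aryl (10 ⇒ 7 + 9).** Removing the guaiacyl group as Grignard reagent 9 (from bromide 8) leaves C1 as an aldehyde, stored as lactol 7. This exposes the sugar hidden in the target. The acetate on O6 in 7 is cleaved by the same reagent, which frees exactly the hydroxyl that has to be oxidised later.

**C2–C3 and C4–C5 (7 ⇒ 3 + 2 × 4), the key disconnection.**
- Both bonds are aldol bonds between C2 units, and both carbinols (C5, then C3) have the configuration that a 2-deoxyribose-5-phosphate aldolase (DERA) imposes.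
- One enzymatic operation joins three achiral aldehydes. It forms two C–C bonds, sets C3 and C5 as a pair (including the axial hydroxyl) and closes the oxane as its lactol.
- No small-molecule catalyst stops a cross-aldol of 4 cleanly after two additions.
- A larger acceptor carrying C7 and a free C6 hydroxyl was not chosen. After the first addition that hydroxyl would hold the intermediate as a five-membered lactol and stall the second addition. The enzyme also prefers the opposite configuration next to the acceptor carbonyl.

**Acceptor (3 ⇒ 1).** Aldehyde 3 is half of the symmetrical alkene 1, so oxidative cleavage of the C=C bond gives two molecules of 3 and nothing else that contains carbon from 1.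

## Alternatives that were turned down

**Alternative 1:** Prins cyclisation (the textbook route).
- *Disconnection:* C1–O5 and C1–C2, with C3–O formed in the same step.
- *Forward key step:* 4-(benzyloxy)-3-methoxybenzaldehyde A1 and the homoallylic alcohol (2S,3S)-2-(benzyloxy)-1-[4-(benzyloxy)phenyl]hex-5-en-3-ol A2 condense under acid to an oxocarbenium ion. This cyclises through a chair, and the C3 cation is captured equatorially to give the all-cis oxane A3.
- *Why turned down:*
  - The chair puts all three substituents equatorial, so A3 is the C3 epimer of what is needed. Correction by Mitsunobu inversion or oxidation/reduction costs two to three steps on the most advanced material.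
  - The oxocarbenium ion from the electron-rich A1 can equilibrate by 2-oxonia-Cope rearrangement and by benzylic ionisation, which threatens C5 and invites side-chain exchange.
  - A2 already contains the two adjacent stereocentres C5 and C6 and needs its own multi-step synthesis, so the precursor is not much simpler than the product.

**Alternative 2:** aldol addition followed by oxa-Michael closure.
- *Disconnection:* C4–C5 and C1–O5.
- *Forward key step:* the methyl ketone enolate of (E)-4-[4-(benzyloxy)-3-methoxyphenyl]but-3-en-2-one A4 adds to (S)-2-(benzyloxy)-3-[4-(benzyloxy)phenyl]propanal A5, whose C6 maps onto the α-carbon of L-tyrosine. This gives the β-hydroxy enone A6. A 6-endo-trig oxa-Michael addition then gives the 2,6-cis oxan-4-one A7, and a bulky hydride delivers the axial C3–OH.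
- *Why turned down:*
  - C5, C1 and C3 are set in three separate operations.
  - An acetate-type aldol has no enolate geometry to use. The 5,6-syn relation needs chelation control, whereas methyl ketone enolates tend to follow the Felkin–Anh (anti) sense.
  - A5 costs four to five steps from the amino acid and is configurationally labile.
  - A6 and A7 are linked by retro-Michael, retro-aldol and dehydration pathways under the very conditions of the closure.

**Alternative 3:** biomimetic p-quinone methide closure.
- *Disconnection:* C1–O5 alone, at the level of the C1–H bond.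
- *Forward key step:* oxidation (quinone or Ag(I) oxidant, or a flavin-dependent 4-alkylphenol oxidase) converts the linear triol (3S,5S,6S)-1-(4-hydroxy-3-methoxyphenyl)-7-(4-hydroxyphenyl)heptane-3,5,6-triol A8 into the p-quinone methide A9. O5 traps A9 by 1,6-addition to give 16.
- *Why turned down:*
  - The step forms one bond and the one stereocentre that thermodynamics gives for free.
  - A8 keeps C3, C5 and C6 on an acyclic chain, where they have to be set one after another.
  - Both rings are 4-alkylphenols, so discrimination of C1 from C7 rests only on one methoxy group.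
  - The C1–H bond of 16 is α-oxygenated and easier to oxidise than that of A8, so over-oxidation is built in.

Key step: step 2

Remark (assumption): recombinant E. coli DERA (EC 4.1.2.4) is treated as a purchasable catalyst. Compounds 1, 4, 8 and 13 are taken as commercial. Locants C1–C7 and O5 always refer to the heptanoid numbering of 16.

## Route

Step 1
Reactants: 1 (Z)-but-2-ene-1,4-diyl diacetate
Product: 3 acetoxyacetaldehyde (2-oxoethyl acetate), via 3,5-bis(acetoxymethyl)-1,2,4-trioxolane 2 (not isolated)
Conditions: O3, CH2Cl2, −78 °C; then Me2S, −78 °C → rt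
Reagents that add atoms: ozone, [O-][O+]=O
Why: Ozonolysis (Criegee mechanism) of the symmetrical alkene gives two identical molecules of 3, and the reductive work-up leaves the acetate untouched. No stereocentre is involved.

Step 2
Reactants: 3 acetoxyacetaldehyde; 4 acetaldehyde (2 equiv)
Product: 7 [(2S,4R)-4,6-dihydroxyoxan-2-yl]methyl acetate (6-O-acetyl-2,4-dideoxy-D-erythro-hexopyranose, anomeric mixture), via (3S)-4-acetoxy-3-hydroxybutanal 5 (not isolated), via (3R,5S)-6-acetoxy-3,5-dihydroxyhexanal 6 (not isolated)
Conditions: DERA (class I aldolase, E. coli, cell-free extract), 4 (2.1 equiv, slow feed), phosphate buffer pH 7.2, 30 °C; extraction with EtOAc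
Reagents that add atoms: none
Why: Class I aldolase mechanism: the active-site lysine condenses with 4 to an enamine that adds to the aldehyde of 3 (C4–C5 bond) to give 5, and 5 returns as acceptor for a second enamine (C2–C3 bond) to give 6. The closest known reaction type is the DERA tandem aldol of α-heteroatom-substituted acetaldehydes (chloro, alkoxy, acyloxy) with two molecules of 4, which is practised on scale for statin side-chain lactols, so 3 lies inside the known acceptor class. Ring closure: 6 closes spontaneously by 6-exo-trig attack of the C5 hydroxyl on the C1 aldehyde to give the oxane hemiacetal 7, and the anomeric mixture at C1 is of no consequence. C5 and C3 are both set by the enzyme, which presents the enamine to the same face of each acceptor carbonyl as in its natural reaction; this gives 5S and then the 1,3-syn carbinol (3R in 6 and 7, the same spatial arrangement as 3S in 16), which is the hydroxyl trans to C6 that is axial in the target. Donor selectivity: only 4 forms the enamine, and 3 and 5 are not accepted as donors. Acceptor selectivity: the inductively activated aldehyde of 3 should outcompete 4 as acceptor, and the slow feed of 4 keeps its self-addition and the deactivation of the enzyme low. Chain-length selectivity: the O-acetyl group keeps 5 from resting as a five-membered lactol, so 5 remains an acceptor, whereas 6 is withdrawn as the stable lactol 7, which stops a third addition and pulls the reversible aldol equilibria forward.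

Step 3
Reactants: 7 [(2S,4R)-4,6-dihydroxyoxan-2-yl]methyl acetate; 8 1-(benzyloxy)-4-bromo-2-methoxybenzene (6 equiv)
Product: 10 (1RS,3S,5S)-1-[4-(benzyloxy)-3-methoxyphenyl]hexane-1,3,5,6-tetrol, via [4-(benzyloxy)-3-methoxyphenyl]magnesium bromide 9 (not isolated)
Conditions: 8, Mg, THF, rt (→ 9); then 7 in THF, 0 °C → rt; aq NH4Cl
Reagents that add atoms: none
Why: Grignard addition to the open-chain aldehyde tautomer of a 2-deoxy lactol: two equivalents of 9 deprotonate the hydroxyls, two cleave the acetate (freeing C6–OH for step 5) and one adds to C1. C3 and C5 are not touched, and C1 is left as a mixture of epimers because step 4 is stereoconvergent.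

Step 4
Reactants: 10 (1RS,3S,5S)-1-[4-(benzyloxy)-3-methoxyphenyl]hexane-1,3,5,6-tetrol
Product: 11 (2R,4S,6S)-2-[4-(benzyloxy)-3-methoxyphenyl]-6-(hydroxymethyl)oxan-4-ol
Conditions: TsOH·H2O (10 mol %), CH2Cl2–THF, 0 °C → rt
Reagents that add atoms: none
Why: Acid-catalysed SN1 cyclodehydration through the p-alkoxybenzyl cation: only the C1 hydroxyl can ionise, and O5 closes the six-membered ring in preference to O6 (seven) or O3 (four). Because C1–O5 re-ionises under the conditions, both C1 epimers should converge on the thermodynamic 2,6-cis oxane (1R) with aryl and CH2OH equatorial. The C1 epimer would have to place the aryl group syn-diaxial to C3–OH or, after ring flip, the CH2OH group axial.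

Step 5
Reactants: 11 (2R,4S,6S)-2-[4-(benzyloxy)-3-methoxyphenyl]-6-(hydroxymethyl)oxan-4-ol
Product: 12 (2S,4S,6R)-6-[4-(benzyloxy)-3-methoxyphenyl]-4-hydroxyoxane-2-carbaldehyde
Conditions: TEMPO (10 mol %), PhI(OAc)2 (1.1 equiv), CH2Cl2, rt
Reagents that add atoms: none
Why: Oxoammonium oxidation is selective for the unhindered primary alcohol over the axial secondary C3–OH and stops at the aldehyde in dry CH2Cl2, and lactol or lactone formation is excluded because C3–OH and C6 are trans on the ring. C5 becomes α to an aldehyde, but its equatorial configuration is also the thermodynamic one.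

Step 6
Reactants: 12 (2S,4S,6R)-6-[4-(benzyloxy)-3-methoxyphenyl]-4-hydroxyoxane-2-carbaldehyde; 13 1-(benzyloxy)-4-(chloromethyl)benzene (3 equiv)
Product: 15 (2R,4S,6S)-2-[4-(benzyloxy)-3-methoxyphenyl]-6-{(1S)-2-[4-(benzyloxy)phenyl]-1-hydroxyethyl}oxan-4-ol, via [4-(benzyloxy)benzyl]magnesium chloride 14 (not isolated)
Conditions: 13, Mg (excess), Et2O, 0 °C (→ 14); 12, MgBr2·OEt2 (2 equiv), CH2Cl2, −78 °C, then 14, −78 °C; aq NH4Cl
Reagents that add atoms: none
Why: Cram-chelate-controlled Grignard addition to an α-alkoxy aldehyde: Mg(II) ties the aldehyde oxygen to O5 in a five-membered chelate, and 14 attacks C6 from the side of H5 rather than that of C4, which gives the 5,6-syn (threo) carbinol, 6S. One equivalent of 14 is spent on C3–OH, and the weakly coordinating solvent and added MgBr2 favour the chelate over the Felkin–Anh arrangement.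

Step 7
Reactants: 15 (2R,4S,6S)-2-[4-(benzyloxy)-3-methoxyphenyl]-6-{(1S)-2-[4-(benzyloxy)phenyl]-1-hydroxyethyl}oxan-4-ol
Product: 16 rhoiptelol B, (1R,3S,5S,6S)-1,5-epoxy-1-(4-hydroxy-3-methoxyphenyl)-7-(4-hydroxyphenyl)heptane-3,6-diol
Conditions: H2 (1 atm), 10% Pd/C, EtOAc–EtOH, rt, stopped after uptake of 2 equiv H2
Reagents that add atoms: none
Why: Catalytic hydrogenolysis cleaves aryl benzyl ethers much faster than the dialkyl-type benzylic C1–O5 bond under neutral conditions. No stereocentre is affected.

## Compound list

1 | (Z)-but-2-ene-1,4-diyl diacetate | CC(=O)OC/C=C\COC(C)=O | starting material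
2 | 3,5-bis(acetoxymethyl)-1,2,4-trioxolane (not isolated) | CC(=O)OCC1OOC(COC(C)=O)O1 | intermediate
3 | acetoxyacetaldehyde (2-oxoethyl acetate) | CC(=O)OCC=O | intermediate
4 | acetaldehyde | CC=O | starting material
5 | (3S)-4-acetoxy-3-hydroxybutanal (not isolated) | O=CC[C@@H](COC(C)=O)O | intermediate
6 | (3R,5S)-6-acetoxy-3,5-dihydroxyhexanal (not isolated) | O=CC[C@H](O)C[C@@H](COC(C)=O)O | intermediate
7 | [(2S,4R)-4,6-dihydroxyoxan-2-yl]methyl acetate (anomeric mixture) | OC1C[C@H](O)C[C@@H](COC(C)=O)O1 | intermediate
8 | 1-(benzyloxy)-4-bromo-2-methoxybenzene | COc1cc(Br)ccc1OCc1ccccc1 | starting material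
9 | [4-(benzyloxy)-3-methoxyphenyl]magnesium bromide (not isolated) | COc1cc([Mg]Br)ccc1OCc1ccccc1 | intermediate
10 | (1RS,3S,5S)-1-[4-(benzyloxy)-3-methoxyphenyl]hexane-1,3,5,6-tetrol (C1 epimers) | COc1cc(C(O)C[C@H](O)C[C@@H](CO)O)ccc1OCc1ccccc1 | intermediate
11 | (2R,4S,6S)-2-[4-(benzyloxy)-3-methoxyphenyl]-6-(hydroxymethyl)oxan-4-ol | COc1cc([C@H]2C[C@H](O)C[C@@H](CO)O2)ccc1OCc1ccccc1 | intermediate
12 | (2S,4S,6R)-6-[4-(benzyloxy)-3-methoxyphenyl]-4-hydroxyoxane-2-carbaldehyde | COc1cc([C@H]2C[C@H](O)C[C@@H](C=O)O2)ccc1OCc1ccccc1 | intermediate
13 | 1-(benzyloxy)-4-(chloromethyl)benzene | ClCc1ccc(OCc2ccccc2)cc1 | starting material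
14 | [4-(benzyloxy)benzyl]magnesium chloride (not isolated) | Cl[Mg]Cc1ccc(OCc2ccccc2)cc1 | intermediate
15 | (2R,4S,6S)-2-[4-(benzyloxy)-3-methoxyphenyl]-6-{(1S)-2-[4-(benzyloxy)phenyl]-1-hydroxyethyl}oxan-4-ol | COc1cc([C@H]2C[C@H](O)C[C@@H]([C@@H](O)Cc3ccc(OCc4ccccc4)cc3)O2)ccc1OCc1ccccc1 | intermediate
16 | rhoiptelol B | COc1cc([C@H]2C[C@H](O)C[C@@H]([C@@H](O)Cc3ccc(O)cc3)O2)ccc1O | target

## Step count and least certain steps

Total step count: 7. Longest linear sequence: 7 steps (1 → 16). Both aryl building blocks are purchased and enter directly.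

**Step 2 (key step).**
- *What may go wrong:* gradual deactivation of the enzyme by 4 and by its condensation products, hydrolysis of the acetate of 3 by esterases in a crude extract, and competing self-addition of 4. Each of these lowers conversion and burdens the extraction of the polar lactol.
- *Fallback (sets out from 3, comes back at 10):*
  - A Ti(IV)–BINOL-catalysed vinylogous Mukaiyama aldol addition of 1-methoxy-1,3-bis(trimethylsilyloxy)buta-1,3-diene to 3 is run with the BINOL enantiomer that gives the 5S carbinol. After acidic desilylation it would give methyl (5S)-6-acetoxy-5-hydroxy-3-oxohexanoate F1.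
  - Narasaka–Prasad reduction (Et2BOMe, NaBH4, THF–MeOH, −78 °C) sets C3 1,3-syn and would give methyl (3R,5S)-6-acetoxy-3,5-dihydroxyhexanoate F2.
  - Excess DIBAL-H at −78 °C takes the methyl ester to the aldehyde level and removes the acetate, to give 2,4-dideoxy-D-erythro-hexopyranose F3.
  - F3 reacts with 9 as in step 3 to give 10.

**Step 3.**
- *What may go wrong:* slow ring opening of the magnesium lactolate, precipitation of the polyalkoxide before C1 has reacted, and retro-aldol cleavage of the β-oxido aldehyde.
- *Fallback (sets out from 7, comes back at 11; the ring is kept closed):*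
  - Oxidation of the lactol (Br2, BaCO3, H2O, 0 °C) would give [(2S,4R)-4-hydroxy-6-oxooxan-2-yl]methyl acetate F4.
  - Silylation (TBSCl, imidazole, DMF) would give [(2S,4R)-4-[(tert-butyldimethylsilyl)oxy]-6-oxooxan-2-yl]methyl acetate F5.
  - Reagent 9 (3.3 equiv, THF, −40 °C) adds once to the lactone and cleaves the acetate to give the hemiketal (4R,6S)-2-[4-(benzyloxy)-3-methoxyphenyl]-4-[(tert-butyldimethylsilyl)oxy]-6-(hydroxymethyl)oxan-2-ol F6.
  - Et3SiH/BF3·OEt2 (CH2Cl2–MeCN, −40 °C) reduces the cyclic oxocarbenium ion by axial hydride delivery to the 2,6-cis oxane [(2S,4S,6R)-6-[4-(benzyloxy)-3-methoxyphenyl]-4-[(tert-butyldimethylsilyl)oxy]oxan-2-yl]methanol F7.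
  - TBAF then gives 11.

**Step 4.**
- *What may go wrong:* loss of a proton from the benzylic cation to give a styrene, followed by ionisation of the then allylic C3 hydroxyl, which would erode the C3 configuration. Intermolecular Friedel–Crafts alkylation of the electron-rich rings is also possible if the reaction is run too concentrated or too long.
- *Fallback (sets out from 10, comes back at 11):*
  - Selective oxidation of the benzylic alcohol (MnO2, EtOAc, rt) would give (3R,5S)-1-[4-(benzyloxy)-3-methoxyphenyl]-3,5,6-trihydroxyhexan-1-one F8.
  - Under Et3SiH/BF3·OEt2 (CH2Cl2–MeCN, −40 °C) F8 closes on O5 and undergoes reductive etherification. C1 is then set kinetically by axial hydride attack on the cyclic oxocarbenium ion, not by equilibration of a benzylic cation.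

**Step 6.**
- *What may go wrong:* poor facial selectivity, because the chelate competes with a Felkin–Anh arrangement and the C3 magnesium alkoxide perturbs the complex. Wurtz coupling during formation of 14 and attack through the ortho position of the benzylic reagent are further risks.
- *Fallback (sets out from 15 as the crude mixture of C6 epimers, comes back at 15):*
  - Dess–Martin oxidation of both secondary alcohols would give (2R,6S)-2-[4-(benzyloxy)-3-methoxyphenyl]-6-{[4-(benzyloxy)phenyl]acetyl}oxan-4-one F9.
  - L-Selectride (THF, −78 °C) then reduces both ketones. It attacks the ring ketone equatorially to restore the axial C3–OH. It reduces the α-alkoxy ketone in the polar Felkin–Anh sense, which for hydride addition leads to the 5,6-syn (6S) carbinol.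
  - C6 is thus set by C=O reduction and not by C–C bond formation.

**Step 7.**
- *What may go wrong:* hydrogenolytic opening of the oxane at the benzylic C1–O5 bond once the phenols are free, because the ring becomes more electron-rich.
- *Fallback (sets out from 15, comes back at 16):* non-reductive, Lewis-acid-mediated debenzylation with BCl3 and pentamethylbenzene as cation scavenger (CH2Cl2, −78 °C), followed by methanolysis of the borates. This fallback makes no new compound (F0).

## Further compounds

F1 | step 2 | methyl (5S)-6-acetoxy-5-hydroxy-3-oxohexanoate | COC(=O)CC(=O)C[C@@H](COC(C)=O)O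
F2 | step 2 | methyl (3R,5S)-6-acetoxy-3,5-dihydroxyhexanoate | COC(=O)C[C@H](O)C[C@@H](COC(C)=O)O
F3 | step 2 | 2,4-dideoxy-D-erythro-hexopyranose, (4R,6S)-6-(hydroxymethyl)oxane-2,4-diol | OC1C[C@H](O)C[C@@H](CO)O1
F4 | step 3 | [(2S,4R)-4-hydroxy-6-oxooxan-2-yl]methyl acetate | O=C1C[C@H](O)C[C@@H](COC(C)=O)O1
F5 | step 3 | [(2S,4R)-4-[(tert-butyldimethylsilyl)oxy]-6-oxooxan-2-yl]methyl acetate | O=C1C[C@H](O[Si](C)(C)C(C)(C)C)C[C@@H](COC(C)=O)O1
F6 | step 3 | (4R,6S)-2-[4-(benzyloxy)-3-methoxyphenyl]-4-[(tert-butyldimethylsilyl)oxy]-6-(hydroxymethyl)oxan-2-ol | COc1cc(C2(O)C[C@H](O[Si](C)(C)C(C)(C)C)C[C@@H](CO)O2)ccc1OCc1ccccc1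
F7 | step 3 | [(2S,4S,6R)-6-[4-(benzyloxy)-3-methoxyphenyl]-4-[(tert-butyldimethylsilyl)oxy]oxan-2-yl]methanol | COc1cc([C@H]2C[C@H](O[Si](C)(C)C(C)(C)C)C[C@@H](CO)O2)ccc1OCc1ccccc1
F8 | step 4 | (3R,5S)-1-[4-(benzyloxy)-3-methoxyphenyl]-3,5,6-trihydroxyhexan-1-one | COc1cc(C(=O)C[C@H](O)C[C@@H](CO)O)ccc1OCc1ccccc1
F9 | step 6 | (2R,6S)-2-[4-(benzyloxy)-3-methoxyphenyl]-6-{[4-(benzyloxy)phenyl]acetyl}oxan-4-one | COc1cc([C@H]2CC(=O)C[C@@H](C(=O)Cc3ccc(OCc4ccccc4)cc3)O2)ccc1OCc1ccccc1
F0 | step 7 | none | none
A1 | alternative 1 | 4-(benzyloxy)-3-methoxybenzaldehyde | COc1cc(C=O)ccc1OCc1ccccc1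
A2 | alternative 1 | (2S,3S)-2-(benzyloxy)-1-[4-(benzyloxy)phenyl]hex-5-en-3-ol | C=CC[C@@H]([C@@H](OCc1ccccc1)Cc1ccc(OCc2ccccc2)cc1)O
A3 | alternative 1 | all-cis Prins product, (2R,4R,6S)-2-[4-(benzyloxy)-3-methoxyphenyl]-6-{(1S)-1-(benzyloxy)-2-[4-(benzyloxy)phenyl]ethyl}oxan-4-ol | COc1cc([C@H]2C[C@@H](O)C[C@@H]([C@@H](OCc3ccccc3)Cc3ccc(OCc4ccccc4)cc3)O2)ccc1OCc1ccccc1
A4 | alternative 2 | (E)-4-[4-(benzyloxy)-3-methoxyphenyl]but-3-en-2-one | COc1cc(/C=C/C(C)=O)ccc1OCc1ccccc1
A5 | alternative 2 | (S)-2-(benzyloxy)-3-[4-(benzyloxy)phenyl]propanal | O=C[C@@H](OCc1ccccc1)Cc1ccc(OCc2ccccc2)cc1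
A6 | alternative 2 | (1E,5S,6S)-6-(benzyloxy)-1-[4-(benzyloxy)-3-methoxyphenyl]-7-[4-(benzyloxy)phenyl]-5-hydroxyhept-1-en-3-one | COc1cc(/C=C/C(=O)C[C@@H]([C@@H](OCc2ccccc2)Cc2ccc(OCc3ccccc3)cc2)O)ccc1OCc1ccccc1
A7 | alternative 2 | (2R,6S)-2-[4-(benzyloxy)-3-methoxyphenyl]-6-{(1S)-1-(benzyloxy)-2-[4-(benzyloxy)phenyl]ethyl}oxan-4-one | COc1cc([C@H]2CC(=O)C[C@@H]([C@@H](OCc3ccccc3)Cc3ccc(OCc4ccccc4)cc3)O2)ccc1OCc1ccccc1
A8 | alternative 3 | (3S,5S,6S)-1-(4-hydroxy-3-methoxyphenyl)-7-(4-hydroxyphenyl)heptane-3,5,6-triol | COc1cc(CC[C@H](O)C[C@@H]([C@@H](O)Cc2ccc(O)cc2)O)ccc1O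
A9 | alternative 3 | p-quinone methide, 2-methoxy-4-[(3S,5S,6S)-3,5,6-trihydroxy-7-(4-hydroxyphenyl)heptylidene]cyclohexa-2,5-dien-1-one | COC1=CC(=CC[C@H](O)C[C@@H]([C@@H](O)Cc2ccc(O)cc2)O)C=CC1=O
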